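36.8% of the G charged is where D peaks, with G at the same figure, if D is used up as fast as G. This symmetric case is our zero of the scale, and we must decide whether cedar or alder is the flask to charge next.

| flask | G | E | remark | time |
|---|---|---|---|---|
| epsilon | 20 mM | 13 mM | run made earlier |  |
| gamma | 20 mM | 41 mM | run made earlier |  |
| cedar | 20 mM | 20.0 mM |  | 2.0 min |
| alder | 20 mM | 50.0 mM |  | 2.0 min |

| run | time / s | G / % | D / % | X / % | J / % |
|---|---|---|---|---|---|
| epsilon | 10.0 | 95.3 | 5.1 | 0 | 1.1 |
| epsilon | 15.0 | 91.8 | 8.2 | 0.3 | 0 |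
| epsilon | 30.0 | 84.8 | 13.7 | 0.5 | 0.4 |
| epsilon | 50.0 | 78.2 | 19.2 | 1.3 | 1.3 |
| epsilon | 60.0 | 75.0 | 21.8 | 0.6 | 2.7 |
| epsilon | 80.0 | 69.7 | 24.8 | 0.8 | 3.5 |
| gamma | 15.0 | 75.6 | 20.8 | 0.1 | 1.9 |
| gamma | 30.0 | 60.5 | 31.1 | 3.2 | 7.2 |
| gamma | 40.0 | 50.9 | 33.4 | 4.3 | 9.9 |
| gamma | 60.0 | 40.1 | 36.0 | 6.1 | 16.2 |
| gamma | 80.0 | 33.3 | 35.8 | 8.4 | 22.3 |

(scatter of a reading: 0.5 percentage points)

1. which of these there is most of at the end, counted by the G in it, cedar (G / D / J / X)
2. which of these there is most of at the end, counted by the G in it, alder (G / D / J / X)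
3. how much there is at the end of the one of these that leads, in percent of the G charged: cedar
4. how much there is at the end of the one of these that leads, in percent of the G charged: alder



1. Let g be the fraction of charged G left and u the logarithm of 1/g. In the symmetric case the fraction held as D is g·u.

2. We test this on the last gamma reading: u is 1.10, so D should be 36.6%, and it reads 35.8%. The last epsilon reading gives 25.2% against 24.8%.

3. We take each step to use one E, so the E used per G charged is 2(1−g)−g·u, which we replace by u up to u of 1, where it is 0.896. With e the equivalents of E charged and c the G charge, u = e(1−exp(−k·c·t)). Gamma's last reading then gives the shared rate constant 0.480 L mol⁻¹ s⁻¹.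

4. For cedar, u is 0.684, so g is 50.4% and D 34.5%. For alder, u is 1.71, so g is 18.1% and D 30.9%. Past u of 1 the line overstates the E used, so alder's g errs high.

5. Gamma's last reading puts 72.6% of what has passed D in J, so alder's J is about 37.1%, more than its D. Cedar stops short of the peak and alder passes it, so we charge cedar for D, which comes out higher there than in alder, and alder for J.

The forecast puts G ahead at 50.5% in cedar and J ahead at 39% in alder, a J above ours, and notes that “mass balance closes”.

The flasks give G leading cedar at 49.8% and J leading alder at 39.2%, with D at 34.7% and 29.0%.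

    E + D → J + L (k = 0.340 L mol⁻¹ s⁻¹)
    G + E → D + L (k = 0.480 L mol⁻¹ s⁻¹)
    E + D → X (k = 0.140 L mol⁻¹ s⁻¹)

The two D steps sum to 0.480 L mol⁻¹ s⁻¹ and the G step is 0.48 L mol⁻¹ s⁻¹. Alder's G puts its clock at 1.86 after 2.00 min, against our 1.71. We carry 0.480 L mol⁻¹ s⁻¹ to a neighbouring flask, which is alder with 5.0 mM of G, or 10.0 equiv of E. It reckons to u of 2.50, g of 8.17% and D of 20.4%. That neighbouring flask keeps 83.5% of its E, close to pseudo-first-order, and ends with G at 7.55% and D at 19.5%.

All runs stem from a simulated flask with constants of no real substance; noise was put on by code.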